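**Retrosynthetic overview**
- The acid comes from its methyl ester, which is cut at the diene C2'–C3' bond (Suzuki–Miyaura) into a chromane (E)-alkenyl boronate (16 skeletal atoms) and a trimethylcyclohexenyl (E)-alkenyl iodide (14 C).
- Chromane half: boronate ⇐ aldehyde (boron-Wittig) ⇐ 2-vinylchromane (ozonolysis) ⇐ Pd-catalysed asymmetric allylic O-alkylation of an (E)-phenol allyl carbonate, which sets C2. The carbonate comes from 4-bromophenol, but-3-en-2-ol (Heck) and a phosphonoacetate (HWE); the aryl bromide later becomes the carboxyl group.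
- Terpenoid half: alkenyl iodide ⇐ Zr-catalysed methylalumination/iodination of a terminal alkyne ⇐ Negishi sp2–sp3 coupling of 2,6,6-trimethylcyclohexenyl triflate (2-methylcyclohexanone, two methylations) with a homopropargylzinc reagent from but-3-yn-1-ol.
- Rings: the benzene and cyclohexene rings come in with the starting materials; the only ring formed is the dihydropyran, in step 8.

Assumption: in step 8 the (R,R)-Trost ligand with the (E)-carbonate is taken to give the (R)-chromane; I could not confirm this sense from memory, so it is checked on the first batch (chiral HPLC, rotation) and, if reversed, the (S,S)-ligand is used with nothing else changed.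

**Chromane half**

Step 1
Reactants: 1 4-bromophenol
Product: 2 4-bromo-2-iodophenol
Conditions: NIS (1.0 equiv), TsOH·H2O (10 mol%), MeCN, 0 °C → rt
Reagents that add atoms: N-iodosuccinimide, O=C1CCC(=O)N1I
Why: Electrophilic aromatic iodination; the para position is blocked by Br, so one equivalent of NIS iodinates the activated ortho position once.

Step 2
Reactants: 2 4-bromo-2-iodophenol
Product: 3 (4-bromo-2-iodophenoxy)tri(propan-2-yl)silane
Conditions: TIPSCl (1.2 equiv), imidazole (2.5 equiv), DMF, rt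
Reagents that add atoms: chlorotri(propan-2-yl)silane, CC(C)[Si](Cl)(C(C)C)C(C)C
Why: Imidazole-promoted O-silylation masks the phenol so it cannot interfere with the Heck step or add (oxa-Michael) to the enoate of step 4.

Step 3
Reactants: 3 (4-bromo-2-iodophenoxy)tri(propan-2-yl)silane; 4 but-3-en-2-ol (racemic)
Product: 5 4-[5-bromo-2-(triisopropylsilyloxy)phenyl]butan-2-one
Conditions: Pd(OAc)2 (3 mol%), n-Bu4NCl, NaHCO3, DMF, 45 °C
Reagents that add atoms: none
Why: Jeffery–Heck arylation of an allylic alcohol; oxidative addition takes C–I over C–Br, and β-hydride elimination towards the carbinol gives the enol and hence the saturated methyl ketone.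

Step 4
Reactants: 5 4-[5-bromo-2-(triisopropylsilyloxy)phenyl]butan-2-one
Product: 6 ethyl (2E)-5-[5-bromo-2-(triisopropylsilyloxy)phenyl]-3-methylpent-2-enoate
Conditions: (EtO)2P(O)CH2CO2Et, NaH, THF, 0 → 50 °C; chromatography removes the minor Z-ester
Reagents that add atoms: triethyl phosphonoacetate, CCOC(=O)CP(=O)(OCC)OCC
Why: Horner–Wadsworth–Emmons olefination of a methyl ketone is E-selective (about 4–5:1), and the geometrically pure E-ester defines the trisubstituted alkene needed for step 8.

Step 5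
Reactants: 6 ethyl (2E)-5-[5-bromo-2-(triisopropylsilyloxy)phenyl]-3-methylpent-2-enoate
Product: 7 (2E)-5-[5-bromo-2-(triisopropylsilyloxy)phenyl]-3-methylpent-2-en-1-ol
Conditions: DIBAL-H (2.3 equiv), CH2Cl2, −78 → −40 °C; Rochelle salt work-up
Reagents that add atoms: none
Why: DIBAL-H 1,2-reduction of the enoate gives the allylic alcohol without touching the aryl bromide, the silyl ether or the alkene geometry.

Step 6
Reactants: 7 (2E)-5-[5-bromo-2-(triisopropylsilyloxy)phenyl]-3-methylpent-2-en-1-ol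
Product: 8 (2E)-5-[5-bromo-2-(triisopropylsilyloxy)phenyl]-3-methylpent-2-en-1-yl methyl carbonate
Conditions: ClCO2Me, pyridine, CH2Cl2, 0 °C
Reagents that add atoms: methyl chloroformate, COC(=O)Cl
Why: O-acylation to the allylic methyl carbonate installs the leaving group that Pd(0) ionises in step 8.

Step 7
Reactants: 8 (2E)-5-[5-bromo-2-(triisopropylsilyloxy)phenyl]-3-methylpent-2-en-1-yl methyl carbonate
Product: 9 (2E)-5-(5-bromo-2-hydroxyphenyl)-3-methylpent-2-en-1-yl methyl carbonate
Conditions: TBAF, AcOH, THF, 0 °C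
Reagents that add atoms: none
Why: Fluoride desilylation buffered with acetic acid frees the phenol without base-induced attack on the carbonate.

Step 8
Reactants: 9 (2E)-5-(5-bromo-2-hydroxyphenyl)-3-methylpent-2-en-1-yl methyl carbonate
Product: 10 (2R)-6-bromo-2-methyl-2-vinylchromane
Conditions: Pd2(dba)3·CHCl3 (2 mol%), (R,R)-DACH-phenyl Trost ligand (6 mol%), AcOH (1 equiv), CH2Cl2, rt
Reagents that add atoms: none
Why: Trost asymmetric allylic alkylation (intramolecular Tsuji–Trost O-alkylation): Pd(0) ionises the carbonate, the phenol closes the six-membered ring at the more substituted allyl terminus, and the chiral ligand selects the allyl face so that quaternary C2 is formed as R (Ar–Br is inert to Pd(0) at rt).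

Step 9
Reactants: 10 (2R)-6-bromo-2-methyl-2-vinylchromane
Product: 12 methyl (2R)-2-methyl-2-vinylchromane-6-carboxylate, via aryllithium 11 (not isolated)
Conditions: n-BuLi (1.05 equiv), THF, −78 °C; cannulate into ClCO2Me (3 equiv), THF, −78 °C
Reagents that add atoms: methyl chloroformate, COC(=O)Cl
Why: Bromine–lithium exchange followed by C-acylation of the aryllithium (inverse addition prevents ketone formation); the ether-bound quaternary centre has no acidic hydrogen and is untouched.

Step 10
Reactants: 12 methyl (2R)-2-methyl-2-vinylchromane-6-carboxylate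
Product: 14 methyl (2R)-2-formyl-2-methylchromane-6-carboxylate, via ozonide 13 (not isolated)
Conditions: O3 (1 equiv, Sudan Red indicator), CH2Cl2, −78 °C; then PPh3, −78 °C → rt
Reagents that add atoms: ozone, [O-][O+]=O
Why: Ozonolysis with reductive work-up cleaves only the vinyl group (the arene is deactivated by the ester), and the α-carbon is quaternary so it cannot epimerise.

Step 11
Reactants: 14 methyl (2R)-2-formyl-2-methylchromane-6-carboxylate
Product: 15 methyl (2R)-2-methyl-2-[(E)-2-(4,4,5,5-tetramethyl-1,3,2-dioxaborolan-2-yl)vinyl]chromane-6-carboxylate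
Conditions: TMP, n-BuLi, THF, 0 °C (→ LiTMP); CH2(Bpin)2, 0 °C; then 14, −78 °C → rt
Reagents that add atoms: bis(4,4,5,5-tetramethyl-1,3,2-dioxaborolan-2-yl)methane, CC1(C)OB(CB2OC(C)(C)C(C)(C)O2)OC1(C)C
Why: Boron-Wittig olefination: the stabilised α-diboryl carbanion adds to the aldehyde much faster than to the benzoate, and syn B–O elimination gives the (E)-alkenyl boronate.

**Terpenoid half**

Step 12
Reactants: 16 2-methylcyclohexanone (racemic)
Product: 18 2,6-dimethylcyclohexanone (cis/trans mixture), via lithium enolate 17 (not isolated)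
Conditions: LDA (1.05 equiv), THF, −78 °C; MeI, −78 °C → rt
Reagents that add atoms: iodomethane, CI
Why: Kinetic enolate alkylation at the less substituted α-carbon; the regiochemistry is not critical because any 2,2-dimethyl isomer also converges on 20 in the next step.

Step 13
Reactants: 18 2,6-dimethylcyclohexanone (cis/trans mixture)
Product: 20 2,2,6-trimethylcyclohexanone (racemic), via lithium enolate 19 (not isolated)
Conditions: LDA (1.1 equiv), THF, −78 → 0 °C; MeI, DMPU, 0 °C → rt
Reagents that add atoms: iodomethane, CI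
Why: Enolate C-methylation builds the gem-dimethyl carbon, and the remaining tertiary α-hydrogen is too hindered for fast over-alkylation.

Step 14
Reactants: 20 2,2,6-trimethylcyclohexanone (racemic)
Product: 22 2,6,6-trimethylcyclohex-1-en-1-yl trifluoromethanesulfonate, via lithium enolate 21 (not isolated)
Conditions: LDA (1.2 equiv), THF, −78 → 0 °C; PhNTf2, 0 °C → rt
Reagents that add atoms: N-phenylbis(trifluoromethanesulfonimide), O=S(=O)(N(c1ccccc1)S(=O)(=O)C(F)(F)F)C(F)(F)F
Why: Enol triflate formation: only one enolate is possible, so O-triflation fixes the tetrasubstituted C=C exactly where the target has it and removes the last stereocentre of this half.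

Step 15
Reactants: 23 but-3-yn-1-ol
Product: 26 4-(trimethylsilyl)but-3-yn-1-ol, via dilithio salt 24 (not isolated), via bis-silyl ether 25 (not isolated)
Conditions: n-BuLi (2.2 equiv), THF, −78 °C; TMSCl (2.3 equiv), −78 °C → rt; then 1 M HCl, rt
Reagents that add atoms: chlorotrimethylsilane, C[Si](C)(C)Cl
Why: Double deprotonation and C,O-bis-silylation followed by selective acidic cleavage of the labile O–Si bond leaves the alkyne capped.

Step 16
Reactants: 26 4-(trimethylsilyl)but-3-yn-1-ol
Product: 27 (4-iodobut-1-yn-1-yl)trimethylsilane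
Conditions: PPh3, imidazole, I2, CH2Cl2, 0 °C → rt
Reagents that add atoms: iodine, II
Why: Appel-type iodination: the alkoxyphosphonium is displaced by iodide in an SN2 step at the primary carbon.

Step 17
Reactants: 27 (4-iodobut-1-yn-1-yl)trimethylsilane; 22 2,6,6-trimethylcyclohex-1-en-1-yl trifluoromethanesulfonate
Product: 29 trimethyl[4-(2,6,6-trimethylcyclohex-1-en-1-yl)but-1-yn-1-yl]silane, via zinc reagent 28 (not isolated)
Conditions: Zn dust (BrCH2CH2Br/TMSCl-activated), THF, 40 °C; then 22, PdCl2(dppf)·CH2Cl2 (5 mol%), LiCl, THF/NMP, 60 °C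
Reagents that add atoms: none
Why: Zinc insertion into the primary C–I bond and Negishi sp2–sp3 cross-coupling with the enol triflate; the wide-bite-angle dppf ligand favours reductive elimination over β-hydride loss and the silyl cap keeps the alkyne out of the catalysis.

Step 18
Reactants: 29 trimethyl[4-(2,6,6-trimethylcyclohex-1-en-1-yl)but-1-yn-1-yl]silane
Product: 30 2-(but-3-yn-1-yl)-1,3,3-trimethylcyclohex-1-ene
Conditions: K2CO3 (0.3 equiv), MeOH, rt
Reagents that add atoms: none
Why: Base-catalysed protodesilylation of the alkynylsilane releases the terminal alkyne.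

Step 19
Reactants: 30 2-(but-3-yn-1-yl)-1,3,3-trimethylcyclohex-1-ene
Product: 32 2-[(3E)-4-iodo-3-methylbut-3-en-1-yl]-1,3,3-trimethylcyclohex-1-ene, via vinylalane 31 (not isolated)
Conditions: Me3Al (2.5 equiv), Cp2ZrCl2 (0.25 equiv), CH2Cl2, 0 °C → rt; then I2, THF, −30 → 0 °C
Reagents that add atoms: trimethylaluminium, C[Al](C)C; iodine, II
Why: Negishi Zr-catalysed carboalumination adds Me and Al syn with Al on the terminal carbon, and iodinolysis with retention gives the (E)-trisubstituted alkenyl iodide while the tetrasubstituted ring alkene stays inert.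

**Coupling and end game**

Step 20
Reactants: 15 methyl (2R)-2-methyl-2-[(E)-2-(4,4,5,5-tetramethyl-1,3,2-dioxaborolan-2-yl)vinyl]chromane-6-carboxylate; 32 2-[(3E)-4-iodo-3-methylbut-3-en-1-yl]-1,3,3-trimethylcyclohex-1-ene
Product: 33 methyl (2R)-2-methyl-2-[(1E,3E)-4-methyl-6-(2,6,6-trimethylcyclohex-1-en-1-yl)hexa-1,3-dien-1-yl]chromane-6-carboxylate
Conditions: PdCl2(dppf)·CH2Cl2 (5 mol%), K3PO4 (3 M aq., 3 equiv), THF, degassed, rt → 40 °C
Reagents that add atoms: none
Why: Suzuki–Miyaura sp2–sp2 coupling joins the two halves with retention at both alkene carbons, giving the (1E,3E)-diene without touching the C2 stereocentre.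

Step 21
Reactants: 33 methyl (2R)-2-methyl-2-[(1E,3E)-4-methyl-6-(2,6,6-trimethylcyclohex-1-en-1-yl)hexa-1,3-dien-1-yl]chromane-6-carboxylate
Product: 35 (2R)-2-methyl-2-[(1E,3E)-4-methyl-6-(2,6,6-trimethylcyclohex-1-en-1-yl)hexa-1,3-dien-1-yl]chromane-6-carboxylic acid, via lithium carboxylate 34 (not isolated)
Conditions: LiOH·H2O (5 equiv), THF/MeOH/H2O 3:1:1, 40 °C; then 1 M HCl to pH 3–4, 0 °C
Reagents that add atoms: lithium hydroxide, [Li+].[OH-]
Why: Saponification (BAc2) and mild acidification give the acid; the stereocentre is quaternary and cannot epimerise, and the cold, weakly acidic work-up protects the dienylic aryl ether.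

**Compound list**
1 | 4-bromophenol | Oc1ccc(Br)cc1 | starting material
2 | 4-bromo-2-iodophenol | Oc1ccc(Br)cc1I | intermediate
3 | (4-bromo-2-iodophenoxy)tri(propan-2-yl)silane | CC(C)[Si](Oc1ccc(Br)cc1I)(C(C)C)C(C)C | intermediate
4 | but-3-en-2-ol (racemic) | C=CC(C)O | starting material
5 | 4-[5-bromo-2-(triisopropylsilyloxy)phenyl]butan-2-one | CC(=O)CCc1cc(Br)ccc1O[Si](C(C)C)(C(C)C)C(C)C | intermediate
6 | ethyl (2E)-5-[5-bromo-2-(triisopropylsilyloxy)phenyl]-3-methylpent-2-enoate | CCOC(=O)/C=C(\C)CCc1cc(Br)ccc1O[Si](C(C)C)(C(C)C)C(C)C | intermediate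
7 | (2E)-5-[5-bromo-2-(triisopropylsilyloxy)phenyl]-3-methylpent-2-en-1-ol | OC/C=C(\C)CCc1cc(Br)ccc1O[Si](C(C)C)(C(C)C)C(C)C | intermediate
8 | (2E)-5-[5-bromo-2-(triisopropylsilyloxy)phenyl]-3-methylpent-2-en-1-yl methyl carbonate | COC(=O)OC/C=C(\C)CCc1cc(Br)ccc1O[Si](C(C)C)(C(C)C)C(C)C | intermediate
9 | (2E)-5-(5-bromo-2-hydroxyphenyl)-3-methylpent-2-en-1-yl methyl carbonate | COC(=O)OC/C=C(\C)CCc1cc(Br)ccc1O | intermediate
10 | (2R)-6-bromo-2-methyl-2-vinylchromane | C=C[C@@]1(C)CCc2cc(Br)ccc2O1 | intermediate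
11 | [(2R)-2-methyl-2-vinylchroman-6-yl]lithium | C=C[C@@]1(C)CCc2cc([Li])ccc2O1 | intermediate
12 | methyl (2R)-2-methyl-2-vinylchromane-6-carboxylate | C=C[C@@]1(C)CCc2cc(C(=O)OC)ccc2O1 | intermediate
13 | methyl (2R)-2-methyl-2-(1,2,4-trioxolan-3-yl)chromane-6-carboxylate (epimers at the trioxolane carbon) | C1OC(OO1)[C@@]2(C)CCc3cc(C(=O)OC)ccc3O2 | intermediate
14 | methyl (2R)-2-formyl-2-methylchromane-6-carboxylate | O=C[C@@]1(C)CCc2cc(C(=O)OC)ccc2O1 | intermediate
15 | methyl (2R)-2-methyl-2-[(E)-2-(4,4,5,5-tetramethyl-1,3,2-dioxaborolan-2-yl)vinyl]chromane-6-carboxylate | CC1(C)OB(/C=C/[C@@]2(C)CCc3cc(C(=O)OC)ccc3O2)OC1(C)C | intermediate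
16 | 2-methylcyclohexanone (racemic) | CC1CCCCC1=O | starting material
17 | lithium 6-methylcyclohex-1-en-1-olate | [Li]OC1=CCCCC1C | intermediate
18 | 2,6-dimethylcyclohexanone (cis/trans mixture) | CC1CCCC(C)C1=O | intermediate
19 | lithium 2,6-dimethylcyclohex-1-en-1-olate | [Li]OC1=C(C)CCCC1C | intermediate
20 | 2,2,6-trimethylcyclohexanone (racemic) | CC1CCCC(C)(C)C1=O | intermediate
21 | lithium 2,6,6-trimethylcyclohex-1-en-1-olate | [Li]OC1=C(C)CCCC1(C)C | intermediate
22 | 2,6,6-trimethylcyclohex-1-en-1-yl trifluoromethanesulfonate | CC1=C(OS(=O)(=O)C(F)(F)F)C(C)(C)CCC1 | intermediate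
23 | but-3-yn-1-ol | C#CCCO | starting material
24 | lithium 4-lithiobut-3-yn-1-olate | [Li]C#CCCO[Li] | intermediate
25 | trimethyl{[4-(trimethylsilyl)but-3-yn-1-yl]oxy}silane | C[Si](C)(C)C#CCCO[Si](C)(C)C | intermediate
26 | 4-(trimethylsilyl)but-3-yn-1-ol | C[Si](C)(C)C#CCCO | intermediate
27 | (4-iodobut-1-yn-1-yl)trimethylsilane | C[Si](C)(C)C#CCCI | intermediate
28 | [4-(trimethylsilyl)but-3-yn-1-yl]zinc iodide | C[Si](C)(C)C#CCC[Zn]I | intermediate
29 | trimethyl[4-(2,6,6-trimethylcyclohex-1-en-1-yl)but-1-yn-1-yl]silane | C[Si](C)(C)C#CCCC1=C(C)CCCC1(C)C | intermediate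
30 | 2-(but-3-yn-1-yl)-1,3,3-trimethylcyclohex-1-ene | C#CCCC1=C(C)CCCC1(C)C | intermediate
31 | dimethyl[(1E)-2-methyl-4-(2,6,6-trimethylcyclohex-1-en-1-yl)but-1-en-1-yl]alumane | C[Al](C)/C=C(\C)CCC1=C(C)CCCC1(C)C | intermediate
32 | 2-[(3E)-4-iodo-3-methylbut-3-en-1-yl]-1,3,3-trimethylcyclohex-1-ene | I/C=C(\C)CCC1=C(C)CCCC1(C)C | intermediate
33 | methyl (2R)-2-methyl-2-[(1E,3E)-4-methyl-6-(2,6,6-trimethylcyclohex-1-en-1-yl)hexa-1,3-dien-1-yl]chromane-6-carboxylate | CC1=C(CC/C(C)=C/C=C/[C@@]2(C)CCc3cc(C(=O)OC)ccc3O2)C(C)(C)CCC1 | intermediate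
34 | lithium (2R)-2-methyl-2-[(1E,3E)-4-methyl-6-(2,6,6-trimethylcyclohex-1-en-1-yl)hexa-1,3-dien-1-yl]chromane-6-carboxylate | CC1=C(CC/C(C)=C/C=C/[C@@]2(C)CCc3cc(C(=O)[O-])ccc3O2)C(C)(C)CCC1.[Li+] | intermediate
35 | (2R)-2-methyl-2-[(1E,3E)-4-methyl-6-(2,6,6-trimethylcyclohex-1-en-1-yl)hexa-1,3-dien-1-yl]chromane-6-carboxylic acid | CC1=C(CC/C(C)=C/C=C/[C@@]2(C)CCc3cc(C(=O)O)ccc3O2)C(C)(C)CCC1 | target

**Step count**
Total steps: 21. Longest linear sequence: 13 (steps 1–11, then 20 and 21, from 4-bromophenol). The terpenoid half is 8 steps to the target from 2-methylcyclohexanone, with a 2-step side branch from but-3-yn-1-ol.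

**Steps most likely to fail, with fallbacks**

Step 17. The triflate carbon is flanked by a quaternary carbon and a substituted alkene carbon, so oxidative addition and transmetalation may be too slow and the zinc reagent may simply be protonated. The fallback sets out from 22 and comes back at 29, replacing the hindered sp2–sp3 coupling by a CO insertion and an unhindered SN2 step. Methoxycarbonylation of 22 (Pd(OAc)2, dppp, CO 1 atm, MeOH, Et3N, DMF, 70 °C) gives methyl 2,6,6-trimethylcyclohex-1-ene-1-carboxylate F1. DIBAL-H (CH2Cl2, −78 °C) reduces it to (2,6,6-trimethylcyclohex-1-en-1-yl)methanol F2. PBr3 (Et2O, 0 °C) converts this to 2-(bromomethyl)-1,3,3-trimethylcyclohex-1-ene F3. Alkylation of 3-lithio-1-(trimethylsilyl)propyne (1-(trimethylsilyl)propyne, n-BuLi, TMEDA, THF, −78 °C) with this primary allylic bromide gives 29.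

Step 8. E-configured carbonates tend to give lower ee than Z ones in this cyclisation, and the sense of induction rests on the assumption above. The fallback sets out from 7 and comes back at 10, setting the stereocentre by reagent control instead. Sharpless asymmetric epoxidation of 7 (Ti(OiPr)4, L-(+)-DET, t-BuOOH, 4 Å MS, CH2Cl2, −20 °C) gives, by analogy with geraniol, [(2S,3S)-3-{2-[5-bromo-2-(triisopropylsilyloxy)phenyl]ethyl}-3-methyloxiran-2-yl]methanol F4. TBAF/AcOH (THF, 0 °C) frees the phenol to give 4-bromo-2-{2-[(2S,3S)-3-(hydroxymethyl)-2-methyloxiran-2-yl]ethyl}phenol F5. Catalytic CSA (CH2Cl2, 0 °C) then triggers 6-exo opening at the tertiary epoxide carbon with inversion, giving (1S)-1-[(2R)-6-bromo-2-methylchroman-2-yl]ethane-1,2-diol F6. NaIO4 (THF/H2O) cleaves the diol to (2R)-6-bromo-2-methylchromane-2-carbaldehyde F7. Wittig methylenation (Ph3PCH3Br, KHMDS, THF, 0 °C) gives 10.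

Step 11. The bulky diboryl carbanion must add to a neopentyl-type aldehyde in the presence of an ester, and the addition may be slow or unselective. The fallback sets out from 14 and comes back at 15 by way of an alkyne. Ohira–Bestmann homologation (dimethyl (1-diazo-2-oxopropyl)phosphonate, K2CO3, MeOH, rt) gives methyl (2R)-2-ethynyl-2-methylchromane-6-carboxylate F8. Zr-catalysed syn-hydroboration (HBpin, Cp2Zr(H)Cl 10 mol%, Et3N 10 mol%, CH2Cl2, 50 °C) gives 15.

**Further compounds**
F1 | step 17 | methyl 2,6,6-trimethylcyclohex-1-ene-1-carboxylate | COC(=O)C1=C(C)CCCC1(C)C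
F2 | step 17 | (2,6,6-trimethylcyclohex-1-en-1-yl)methanol | OCC1=C(C)CCCC1(C)C
F3 | step 17 | 2-(bromomethyl)-1,3,3-trimethylcyclohex-1-ene | BrCC1=C(C)CCCC1(C)C
F4 | step 8 | [(2S,3S)-3-{2-[5-bromo-2-(triisopropylsilyloxy)phenyl]ethyl}-3-methyloxiran-2-yl]methanol | OC[C@@H]1O[C@@]1(C)CCc1cc(Br)ccc1O[Si](C(C)C)(C(C)C)C(C)C
F5 | step 8 | 4-bromo-2-{2-[(2S,3S)-3-(hydroxymethyl)-2-methyloxiran-2-yl]ethyl}phenol | OC[C@@H]1O[C@@]1(C)CCc1cc(Br)ccc1O
F6 | step 8 | (1S)-1-[(2R)-6-bromo-2-methylchroman-2-yl]ethane-1,2-diol | OC[C@H](O)[C@@]1(C)CCc2cc(Br)ccc2O1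
F7 | step 8 | (2R)-6-bromo-2-methylchromane-2-carbaldehyde | O=C[C@@]1(C)CCc2cc(Br)ccc2O1
F8 | step 11 | methyl (2R)-2-ethynyl-2-methylchromane-6-carboxylate | C#C[C@@]1(C)CCc2cc(C(=O)OC)ccc2O1
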